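**Retrosynthetic overview**
- The strategy rests on ring A. It is a 2,4-dimethoxyphloroglucinol with one C–H only, C4a, which lies between O1 and O5. In the free resorcinol 5 these two oxygens are equivalent, so a single etherification builds O1–C2 and leaves the O5 phenol next to C4a.
- Ring C is the only ring formed; rings A and B are bought. It closes at C4–C4a when C4a of the O5 magnesium phenolate attacks a tethered α-benzyloxy aldehyde (14 → 17).
- O1–C2 comes from an inverting Mitsunobu etherification of syn alcohol 12 with 5. C2 and C3 come from an Evans syn glycolate aldol on 3,4,5-tris(benzyloxy)benzaldehyde, which delivers O3 already benzylated.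
- Resorcinol 5 is made from 2,6-dimethoxyphenol by O-benzylation, 4,6-dibromination, double borylation and oxidation.
- One hydrogenolysis of five benzyl ethers ends the route.

Key step: step 10

Remark on the chemistry: the target SMILES is read as (2R,3S,4R), which is 2,3-trans-3,4-trans. Flavan numbering (O1, C2, C3, C4, C4a, C5–C8, C8a, primed atoms for ring B) is used for ring atoms from compound 13 onward.

**Step 1**
Reactants: 1 2,6-dimethoxyphenol
Product: 2 2-(benzyloxy)-1,3-dimethoxybenzene
Conditions: BnBr, K2CO3, DMF, 60 °C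
Reagents that add atoms: benzyl bromide, BrCc1ccccc1
Why: Williamson ether synthesis on an acidic phenol, with benzyl chosen so that O7 is unmasked together with all other benzyl ethers in the last step.

**Step 2**
Reactants: 2 2-(benzyloxy)-1,3-dimethoxybenzene
Product: 3 3-(benzyloxy)-1,5-dibromo-2,4-dimethoxybenzene
Conditions: NBS (2.1 equiv), MeCN, 0 °C → rt, dark
Reagents that add atoms: N-bromosuccinimide, O=C1CCC(=O)N1Br
Why: Electrophilic aromatic bromination, in which each attacked carbon is para to one methoxy group and ortho to the other while the remaining carbon is activated only by the out-of-plane central benzyloxy group, so the 4,6-dibromide pattern known for pyrogallol triethers should form.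

**Step 3**
Reactants: 3 3-(benzyloxy)-1,5-dibromo-2,4-dimethoxybenzene
Product: 4 2,2'-[5-(benzyloxy)-4,6-dimethoxy-1,3-phenylene]bis(4,4,5,5-tetramethyl-1,3,2-dioxaborolane)
Conditions: B2pin2 (2.5 equiv), PdCl2(dppf) (5 mol %), KOAc, 1,4-dioxane, 90 °C
Reagents that add atoms: bis(pinacolato)diboron, CC1(C)OB(OC1(C)C)B1OC(C)(C)C(C)(C)O1
Why: Double Miyaura borylation, feasible because each C–Br bond has only one ortho substituent and KOAc is too weak a base to start Suzuki homocoupling.

**Step 4**
Reactants: 4 the bis(boronate)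
Product: 5 5-(benzyloxy)-4,6-dimethoxybenzene-1,3-diol
Conditions: 30 % H2O2, aq NaOH, THF, 0 °C, argon; then 1 M HCl
Reagents that add atoms: hydrogen peroxide, OO
Why: Oxidation of aryl boronates with basic hydrogen peroxide (1,2-aryl shift from boron to oxygen) puts OH on the carbon that carried boron, and cold, brief, oxygen-free handling protects the electron-rich resorcinol.

**Step 5**
Reactants: 6 (R)-4-benzyloxazolidin-2-one; 7 (benzyloxy)acetyl chloride
Product: 8 (R)-4-benzyl-3-[(benzyloxy)acetyl]oxazolidin-2-one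
Conditions: Et3N, DMAP (cat.), CH2Cl2, 0 °C → rt
Reagents that add atoms: none
Why: DMAP-catalysed N-acylation of the oxazolidinone with an acid chloride, which touches no stereocentre.

**Step 6**
Reactants: 8 (R)-4-benzyl-3-[(benzyloxy)acetyl]oxazolidin-2-one; 9 3,4,5-tris(benzyloxy)benzaldehyde
Product: 11 (R)-4-benzyl-3-{(2R,3S)-2-(benzyloxy)-3-hydroxy-3-[3,4,5-tris(benzyloxy)phenyl]propanoyl}oxazolidin-2-one, via Z dibutylboron enolate 10 (not isolated)
Conditions: n-Bu2BOTf, Et3N, CH2Cl2, −78 → 0 °C; 9, −78 → 0 °C; NaH2PO4/Na2HPO4 buffer (pH 7), MeOH, 30 % H2O2, 0 °C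
Reagents that add atoms: none
Why: Evans syn aldol reaction, in which Z enolate 10 reacts through a chair Zimmerman–Traxler transition state on the face away from the benzyl group of the R auxiliary, setting 2R (the later C3) and 3S (the carbinol that becomes C2 after inversion).

**Step 7**
Reactants: 11 the aldol adduct
Product: 12 (2R,3S)-2-(benzyloxy)-3-hydroxy-N-methoxy-N-methyl-3-[3,4,5-tris(benzyloxy)phenyl]propanamide
Conditions: MeONHMe·HCl, AlMe3, CH2Cl2, −10 → 0 °C; aq KNaC4H4O6 (tartrate)
Reagents that add atoms: N,O-dimethylhydroxylamine hydrochloride, CNOC.Cl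
Why: Aluminium amide transamidation of an aldol imide to the Weinreb amide, helped by the free β-hydroxyl group, releases the auxiliary and gives a carbonyl group that is a weaker carbon acid than an ester and stops at the aldehyde on hydride reduction.

**Step 8**
Reactants: 12 the syn hydroxy Weinreb amide; 5 5-(benzyloxy)-4,6-dimethoxybenzene-1,3-diol
Product: 13 (2R,3R)-2-(benzyloxy)-3-[3-(benzyloxy)-5-hydroxy-2,4-dimethoxyphenoxy]-N-methoxy-N-methyl-3-[3,4,5-tris(benzyloxy)phenyl]propanamide
Conditions: 5 (3 equiv), n-Bu3P, N,N,N',N'-tetramethylazodicarboxamide (TMAD), toluene, 0 °C → rt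
Reagents that add atoms: none
Why: Mitsunobu etherification with SN2 inversion at the benzylic carbinol (3S to 3R, the 2,3-trans relation), in which the equivalence of the two OH groups of 5 allows one monoether only, the excess of 5 holds back a second etherification, and the non-polar solvent, the electron-withdrawing α-substituents and the weakly electrophilic azo reagent should suppress ionisation, elimination and C-amination of the arene.

**Step 9**
Reactants: 13 the aryl ether Weinreb amide
Product: 14 (2R,3R)-2-(benzyloxy)-3-[3-(benzyloxy)-5-hydroxy-2,4-dimethoxyphenoxy]-3-[3,4,5-tris(benzyloxy)phenyl]propanal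
Conditions: i-Bu2AlH (2.5 equiv), THF, −78 °C; aq KNaC4H4O6 (tartrate); used crude
Reagents that add atoms: none
Why: Weinreb amide reduction, in which the phenol consumes the first equivalent of hydride and the next stops at the aldehyde stage, so the aldehyde is reached by reduction, the oxidation-sensitive free phenol never meets an oxidant, and C2 and C3 are untouched at −78 °C.

**Step 10**
Reactants: 14 the phenol aldehyde
Product: 17 (2R,3S,4R)-3,7-bis(benzyloxy)-6,8-dimethoxy-2-[3,4,5-tris(benzyloxy)phenyl]chromane-4,5-diol, via bromomagnesium phenolate 15 (not isolated), via dienone bromomagnesium alkoxide 16 (not isolated)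
Conditions: MesMgBr (2,4,6-Me3C6H2MgBr, 1.0 M in Et2O, 1.0 equiv), CH2Cl2 (0.005 M), −78 → 0 °C; NaH2PO4/Na2HPO4 buffer (pH 7)
Reagents that add atoms: none
Why: Proposed new method: MesMgBr takes only the phenolic proton, leaving no amine or surplus base that could enolise the β-aryloxy aldehyde, and in the weakly coordinating medium the magnesium of phenolate 15 binds the tethered aldehyde oxygen, so that C4a (ortho to O5 and O1, para to O7) adds to the carbonyl carbon C4 to give dienone alkoxide 16, whose 4a-proton then passes to the alkoxide and restores ring A. The closest known reaction type is the ortho-specific hydroxyalkylation of bromomagnesium phenolates with aldehydes, α-alkoxy aldehydes included, which is a metal-templated Friedel–Crafts or phenolate aldol addition; its use within one molecule to close a chroman ring is the untested part. Ring C closes by forming C4–C4a in a 6-(enolendo)-exo-trig mode, with O5–C5=C4a as the enolate and the C=O bond outside the new ring. C4 is controlled by the existing centres C2 and C3 through a trans-fused double chair, in which the six-membered O5–Mg–O4 chelate shares the forming bond with a chair-like ring C that carries the C2 aryl, C3 benzyloxy and C4–O4 bonds equatorial and turns only H4 over ring A; this arrangement gives O4 trans to O3 (4R), and no chelate to O3 is counted on, because magnesium held between O5 and O4 lies anti to C3. Site selectivity within ring A needs no control because C4a is its only C–H, and closure onto C2' or C6' of ring B to an indanol, a real risk under acid promotion, should be outrun because only ring A is a phenolate and carries the metal. High dilution and temperatures up to 0 °C should hold back loss of the aryloxide by β-elimination, epimerisation at C3 and ortho-quinone methide formation from the product salt.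

**Step 11**
Reactants: 17 the penta-O-benzyl flavan-3,4-diol
Product: 18 (2R,3S,4R)-6,8-dimethoxy-2-(3,4,5-trihydroxyphenyl)chromane-3,4,5,7-tetrol (target)
Conditions: H2 (1 atm), 10 % Pd/C (washed acid-free), THF–EtOAc, rt
Reagents that add atoms: none
Why: Catalytic hydrogenolysis of four aryl benzyl ethers and one alkyl benzyl ether, during which the benzylic C4–OH and C2–O1 bonds should survive on an acid-free catalyst in a non-alcoholic solvent because they need acid activation or forcing conditions, and no stereocentre is involved.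

**Compound list**
1 | 2,6-dimethoxyphenol | COc1cccc(OC)c1O | starting material
2 | 2-(benzyloxy)-1,3-dimethoxybenzene | COc1cccc(OC)c1OCc1ccccc1 | intermediate
3 | 3-(benzyloxy)-1,5-dibromo-2,4-dimethoxybenzene | COc1c(Br)cc(Br)c(OC)c1OCc1ccccc1 | intermediate
4 | 2,2'-[5-(benzyloxy)-4,6-dimethoxy-1,3-phenylene]bis(4,4,5,5-tetramethyl-1,3,2-dioxaborolane) | COc1c(B2OC(C)(C)C(C)(C)O2)cc(B2OC(C)(C)C(C)(C)O2)c(OC)c1OCc1ccccc1 | intermediate
5 | 5-(benzyloxy)-4,6-dimethoxybenzene-1,3-diol | COc1c(O)cc(O)c(OC)c1OCc1ccccc1 | intermediate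
6 | (R)-4-benzyloxazolidin-2-one | O=C1N[C@H](Cc2ccccc2)CO1 | starting material
7 | (benzyloxy)acetyl chloride | O=C(Cl)COCc1ccccc1 | starting material
8 | (R)-4-benzyl-3-[(benzyloxy)acetyl]oxazolidin-2-one | O=C1OC[C@@H](Cc2ccccc2)N1C(=O)COCc1ccccc1 | intermediate
9 | 3,4,5-tris(benzyloxy)benzaldehyde | O=Cc1cc(OCc2ccccc2)c(OCc2ccccc2)c(OCc2ccccc2)c1 | starting material
10 | Z dibutylboron enolate of 8 (not isolated) | CCCCB(CCCC)O/C(=C\OCc1ccccc1)N1C(=O)OC[C@H]1Cc1ccccc1 | intermediate
11 | (R)-4-benzyl-3-{(2R,3S)-2-(benzyloxy)-3-hydroxy-3-[3,4,5-tris(benzyloxy)phenyl]propanoyl}oxazolidin-2-one | O=C1OC[C@@H](Cc2ccccc2)N1C(=O)[C@H](OCc1ccccc1)[C@@H](O)c1cc(OCc2ccccc2)c(OCc2ccccc2)c(OCc2ccccc2)c1 | intermediate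
12 | (2R,3S)-2-(benzyloxy)-3-hydroxy-N-methoxy-N-methyl-3-[3,4,5-tris(benzyloxy)phenyl]propanamide | CON(C)C(=O)[C@H](OCc1ccccc1)[C@@H](O)c1cc(OCc2ccccc2)c(OCc2ccccc2)c(OCc2ccccc2)c1 | intermediate
13 | (2R,3R)-2-(benzyloxy)-3-[3-(benzyloxy)-5-hydroxy-2,4-dimethoxyphenoxy]-N-methoxy-N-methyl-3-[3,4,5-tris(benzyloxy)phenyl]propanamide | CON(C)C(=O)[C@H](OCc1ccccc1)[C@H](Oc1cc(O)c(OC)c(OCc2ccccc2)c1OC)c1cc(OCc2ccccc2)c(OCc2ccccc2)c(OCc2ccccc2)c1 | intermediate
14 | (2R,3R)-2-(benzyloxy)-3-[3-(benzyloxy)-5-hydroxy-2,4-dimethoxyphenoxy]-3-[3,4,5-tris(benzyloxy)phenyl]propanal (key-step precursor) | O=C[C@H](OCc1ccccc1)[C@H](Oc1cc(O)c(OC)c(OCc2ccccc2)c1OC)c1cc(OCc2ccccc2)c(OCc2ccccc2)c(OCc2ccccc2)c1 | intermediate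
15 | bromomagnesium O5-phenolate of 14 (not isolated) | O=C[C@H](OCc1ccccc1)[C@H](Oc1cc(O[Mg]Br)c(OC)c(OCc2ccccc2)c1OC)c1cc(OCc2ccccc2)c(OCc2ccccc2)c(OCc2ccccc2)c1 | intermediate
16 | ring-closed 4a-H cyclohexa-2,4-dien-5-one, bromomagnesium 4-alkoxide, 4a-H anti to 4-H (not isolated) | COC1=C(OCc2ccccc2)C(OC)=C2O[C@H](c3cc(OCc4ccccc4)c(OCc4ccccc4)c(OCc4ccccc4)c3)[C@@H](OCc3ccccc3)[C@H](O[Mg]Br)[C@H]2C1=O | intermediate
17 | (2R,3S,4R)-3,7-bis(benzyloxy)-6,8-dimethoxy-2-[3,4,5-tris(benzyloxy)phenyl]chromane-4,5-diol (key-step product) | COc1c(OCc3ccccc3)c(OC)c2c(c1O)[C@@H](O)[C@H](OCc3ccccc3)[C@@H](c1cc(OCc3ccccc3)c(OCc3ccccc3)c(OCc3ccccc3)c1)O2 | intermediate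
18 | (2R,3S,4R)-6,8-dimethoxy-2-(3,4,5-trihydroxyphenyl)chromane-3,4,5,7-tetrol | COc1c(O)c(OC)c2c(c1O)[C@@H](O)[C@H](O)[C@@H](c1cc(O)c(O)c(O)c1)O2 | target

Total step count: 11
Longest linear sequence: 8 (steps 1–4, then 8–11)

**Steps most likely to fail**

**1. Step 10.** The aldehyde may lose the aryloxide by β-elimination or epimerise at C3 faster than C4a attacks. The two aldehyde faces may also be poorly differentiated.

The fallback uses known chemistry, sets out from 13 and comes back at 18. It closes the same C4–C4a bond as a Parham-type anionic cyclisation at the acid oxidation level, and C4 is then set by hydride.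
- 13 is iodinated at C4a, its only ring A C–H (NIS, CH2Cl2, −20 °C), to give the iodophenol F1.
- O5 is benzylated (BnBr, K2CO3, DMF, rt) to give the aryl iodide F2.
- Iodine–lithium exchange (n-BuLi, THF, −90 °C) lets the aryllithium attack the internal Weinreb amide to give the chroman-4-one F3.
- NaBH4 (THF–MeOH, 0 °C) delivers hydride axially, the known course for 2,3-trans-dihydroflavonol ethers, to give the 3,4-trans alcohol F4.
- Hydrogenolysis of its six benzyl ethers under the conditions of step 11 gives 18.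

**2. Step 8.** Partial ionisation at the electron-rich benzylic carbon would erode the inversion. Elimination toward the conjugated enol ether, sluggish substitution at the crowded carbinol and a second etherification are the other failure modes.

The fallback sets out from 9 and 5 and comes back at 14. It makes O1–C2 by base-mediated SN2 opening of an enantiopure epoxide, which involves no activated alcohol and no acidic α-hydrogen.
- 9 is homologated by Horner–Wadsworth–Emmons olefination (triethyl phosphonoacetate, NaH, THF) to the ethyl cinnamate F5.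
- Reduction (i-Bu2AlH, CH2Cl2, −78 °C) gives the allylic alcohol F6.
- Sharpless asymmetric epoxidation (Ti(OiPr)4, L-(+)-diethyl tartrate, t-BuOOH, 4 Å sieves, CH2Cl2, −20 °C) gives the (2S,3S)-epoxy alcohol F7.
- The sodium phenolate of 5 (excess 5, aq NaOH, dioxane, 70 °C, argon) opens the epoxide at the benzylic carbon with inversion. This gives the aryloxy diol F8, whose two centres already match C2 and C3 of 14.
- The diol is tied up as the benzylidene acetal F9 (PhCH(OMe)2, PPTS, CH2Cl2).
- The only OH left, the O5 phenol, is silylated (TBSCl, imidazole, DMF) to the silyl ether F10.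
- i-Bu2AlH (CH2Cl2, 0 °C) opens the acetal at its less hindered oxygen, which leaves benzyl on O3 and frees the primary alcohol F11.
- With the phenol masked, Dess–Martin oxidation (NaHCO3, CH2Cl2) gives the silylated aldehyde F12.
- Buffered fluoride (Bu4NF, AcOH, THF, 0 °C) releases 14.

**3. Step 11.** The benzylic 4-hydroxyl group may be lost by hydrogenolysis, or solvolysed on an acidic catalyst surface, while the slower alkyl benzyl ether at O3 is still being cleaved.

The fallback sets out from 17 and comes back at 18. C4 is kept as a ketone during debenzylation and the alcohol is restored last, without palladium.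
- Activated MnO2 (CH2Cl2, rt) oxidises the benzylic alcohol to the dihydroflavonol ether F13.
- Hydrogenolysis (H2, Pd/C, THF–EtOAc) gives the free dihydroflavonol F14, whose hydrogen-bonded aryl ketone should resist reduction.
- NaBH4 (EtOH, 0 °C, neutral work-up) gives the 3,4-trans diol 18, the known course for 2,3-trans-dihydroflavonols.

The same detour would merge any 3,4-cis epimer from step 10, since both epimers give the same ketone.

**Further compounds**
F1 | step 10 | (2R,3R)-2-(benzyloxy)-3-[5-(benzyloxy)-3-hydroxy-2-iodo-4,6-dimethoxyphenoxy]-N-methoxy-N-methyl-3-[3,4,5-tris(benzyloxy)phenyl]propanamide | CON(C)C(=O)[C@H](OCc1ccccc1)[C@H](Oc1c(I)c(O)c(OC)c(OCc2ccccc2)c1OC)c1cc(OCc2ccccc2)c(OCc2ccccc2)c(OCc2ccccc2)c1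
F2 | step 10 | (2R,3R)-2-(benzyloxy)-3-[3,5-bis(benzyloxy)-2-iodo-4,6-dimethoxyphenoxy]-N-methoxy-N-methyl-3-[3,4,5-tris(benzyloxy)phenyl]propanamide | CON(C)C(=O)[C@H](OCc1ccccc1)[C@H](Oc1c(I)c(OCc2ccccc2)c(OC)c(OCc2ccccc2)c1OC)c1cc(OCc2ccccc2)c(OCc2ccccc2)c(OCc2ccccc2)c1
F3 | step 10 | (2R,3R)-3,5,7-tris(benzyloxy)-6,8-dimethoxy-2-[3,4,5-tris(benzyloxy)phenyl]chroman-4-one | COc1c(OCc3ccccc3)c(OC)c2c(c1OCc1ccccc1)C(=O)[C@H](OCc3ccccc3)[C@@H](c1cc(OCc3ccccc3)c(OCc3ccccc3)c(OCc3ccccc3)c1)O2
F4 | step 10 | (2R,3S,4R)-3,5,7-tris(benzyloxy)-6,8-dimethoxy-2-[3,4,5-tris(benzyloxy)phenyl]chroman-4-ol | COc1c(OCc3ccccc3)c(OC)c2c(c1OCc1ccccc1)[C@@H](O)[C@H](OCc3ccccc3)[C@@H](c1cc(OCc3ccccc3)c(OCc3ccccc3)c(OCc3ccccc3)c1)O2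
F5 | step 8 | ethyl (E)-3-[3,4,5-tris(benzyloxy)phenyl]prop-2-enoate | CCOC(=O)/C=C/c1cc(OCc2ccccc2)c(OCc2ccccc2)c(OCc2ccccc2)c1
F6 | step 8 | (E)-3-[3,4,5-tris(benzyloxy)phenyl]prop-2-en-1-ol | OC/C=C/c1cc(OCc2ccccc2)c(OCc2ccccc2)c(OCc2ccccc2)c1
F7 | step 8 | {(2S,3S)-3-[3,4,5-tris(benzyloxy)phenyl]oxiran-2-yl}methanol | OC[C@@H]1O[C@H]1c1cc(OCc2ccccc2)c(OCc2ccccc2)c(OCc2ccccc2)c1
F8 | step 8 | (2S,3R)-3-[3-(benzyloxy)-5-hydroxy-2,4-dimethoxyphenoxy]-3-[3,4,5-tris(benzyloxy)phenyl]propane-1,2-diol | OC[C@H](O)[C@H](Oc1cc(O)c(OC)c(OCc2ccccc2)c1OC)c1cc(OCc2ccccc2)c(OCc2ccccc2)c(OCc2ccccc2)c1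
F9 | step 8 | 1,2-O-benzylidene acetal of F8 (both acetal epimers) | c1ccccc1C1OC[C@H](O1)[C@H](Oc1cc(O)c(OC)c(OCc2ccccc2)c1OC)c1cc(OCc2ccccc2)c(OCc2ccccc2)c(OCc2ccccc2)c1
F10 | step 8 | O5-tert-butyldimethylsilyl ether of F9 | c1ccccc1C1OC[C@H](O1)[C@H](Oc1cc(O[Si](C)(C)C(C)(C)C)c(OC)c(OCc2ccccc2)c1OC)c1cc(OCc2ccccc2)c(OCc2ccccc2)c(OCc2ccccc2)c1
F11 | step 8 | (2S,3R)-2-(benzyloxy)-3-[3-(benzyloxy)-5-(tert-butyldimethylsilyloxy)-2,4-dimethoxyphenoxy]-3-[3,4,5-tris(benzyloxy)phenyl]propan-1-ol | OC[C@H](OCc1ccccc1)[C@H](Oc1cc(O[Si](C)(C)C(C)(C)C)c(OC)c(OCc2ccccc2)c1OC)c1cc(OCc2ccccc2)c(OCc2ccccc2)c(OCc2ccccc2)c1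
F12 | step 8 | (2R,3R)-2-(benzyloxy)-3-[3-(benzyloxy)-5-(tert-butyldimethylsilyloxy)-2,4-dimethoxyphenoxy]-3-[3,4,5-tris(benzyloxy)phenyl]propanal | O=C[C@H](OCc1ccccc1)[C@H](Oc1cc(O[Si](C)(C)C(C)(C)C)c(OC)c(OCc2ccccc2)c1OC)c1cc(OCc2ccccc2)c(OCc2ccccc2)c(OCc2ccccc2)c1
F13 | step 11 | (2R,3R)-3,7-bis(benzyloxy)-5-hydroxy-6,8-dimethoxy-2-[3,4,5-tris(benzyloxy)phenyl]chroman-4-one | COc1c(OCc3ccccc3)c(OC)c2c(c1O)C(=O)[C@H](OCc3ccccc3)[C@@H](c1cc(OCc3ccccc3)c(OCc3ccccc3)c(OCc3ccccc3)c1)O2
F14 | step 11 | (2R,3R)-3,5,7-trihydroxy-6,8-dimethoxy-2-(3,4,5-trihydroxyphenyl)chroman-4-one | COc1c(O)c(OC)c2c(c1O)C(=O)[C@H](O)[C@@H](c1cc(O)c(O)c(O)c1)O2
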